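The data were generated by integration on assumed constants; scatter was added.

If each substrate lost arrives as solvolysis product, the two curves mirror each other and one first-order constant reads off either; take that mirror case, a share of 1, as the zero of the scale.

- gamma: substrate 10 mM; first nucleophile 9 mM; second nucleophile 50 mM; run made earlier
- flask: substrate 10 mM; first nucleophile 6.00 mM; second nucleophile 50.0 mM; time 6.0 h

gamma run (percent of the substrate charged)

| time / min | substrate / % | solvolysis product / % | target / % |
|---|---|---|---|
| 3.00 | 96 | 2 | 0 |
| 10.0 | 93 | 3 | 1 |
| 15.0 | 97 | 6 | 0 |
| 25.0 | 87 | 11 | 0 |
| 40.0 | 79 | 15 | 0 |

(scatter of a reading: 1.5 percentage points)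

- the state of affairs at 6.0 h: stopped, and by what, or still going (it is still moving / the first nucleophile has run out first / forward and back rates have come level / all of the substrate has reacted / the second nucleophile has run out first)
- how much of the substrate has reacted by 6.0 h
- how much solvolysis product there is at 6.0 h, in percent of the substrate charged

- what was read earlier has a scatter of 1.5 percentage points, one standard deviation
- the reaction counts as stopped when no species that holds the substrate changes by six tenths of a point or more over the second half of the time

Read the constant twice from the gamma run at 40.0 min. From the substrate left, 79%, get 0.00589 min⁻¹; call this logarithm of charge over remainder, per unit time, the loss constant. From the solvolysis product, 15%, get 0.00406 min⁻¹, which is smaller. At that reading the balance lacks 6 percentage points, against a scatter of 1.5 points per reading. The substrate way counts what leaves and the product way counts what arrives, so a second exit lowers the product way and leaves the substrate way untouched: keep the loss constant.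

The target reads 0% at 40.0 min in the gamma run, so treat the first nucleophile as unused and its cut from 9 mM to 6.00 mM as harmless. For the flask, the loss constant then gives 88.0% reacted by 6.0 h, with substrate still falling 23 points over the second half. Read the arriving share on the mirror scale: 71.4% at 40.0 min, 84.6% at 25.0 min. That puts the solvolysis product between 62.9% and 74.5%.

The forecast differs from this reckoning in its numbers: it says it is still moving, with 83% reacted (70% to 91%) and 78% solvolysis product (58% to 88%), on the ground that “Nearly all of the loss appears as solvolysis product”.

The flask gives 84.3% reacted, less than the reckoned figure, and 73.9% solvolysis product, inside the reckoned bracket; at 6.0 h, it is still moving, with 24 points of movement over the second half. In the flask, substrate fell to 39.6% at 3.00 h and 15.7% at 6.00 h, while the intermediate that substrate turns into stood at 0.00669% at 3.00 h, in a steady state with making over using at 1.00 at 1.77 h. By 6.00 h the other capture product held 10.3% and the target 0.00553% of the substrate charged, and the first nucleophile stood at >99.9% of its own charge.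

    second nucleophile + intermediate → other capture product (k = 1.26 M⁻¹ s⁻¹)
    substrate → intermediate (k = 8.58 × 10⁻⁵ s⁻¹)
    intermediate → side product (k = 2.95 × 10⁻⁴ s⁻¹)
    first nucleophile + intermediate ⇌ target (K = 347 M⁻¹, k = 10.7 M⁻¹ s⁻¹)
    intermediate → solvolysis product (k = 0.446 s⁻¹)

Take the neighbour, the same charge read at 1.5 h: the loss constant gives 41.2% reacted, and the two shares give 29.4% to 34.9% solvolysis product. That flask gives 37.1% and 32.5%.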